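- I freeze one ratio.

| setting | Tuesday's | Saturday's | flask |
|---|---|---|---|
| substrate | 0.50 M | 0.50 M | 0.50 M |
| reagent | 0.28 M | 1.1 M | 0.550 M |
| remark | run made earlier | run made earlier |  |
| time |  |  | 20 h |

| run | time / h | single product / % | substrate / % |
|---|---|---|---|
| Tuesday's | 0.333 | 5 | 97 |
| Tuesday's | 1.33 | 5 | 85 |
| Tuesday's | 5.00 | 2 | 56 |
| Tuesday's | 20.0 | 2 | 34 |
| Saturday's | 0.333 | 11 | 81 |
| Saturday's | 1.33 | 16 | 47 |
| Saturday's | 5.00 | 17 | 11 |
| Saturday's | 20.0 | 10 | 0 |

(scatter of a reading: 1.5 percentage points)

* the moment within 20 h at which there is most single product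
* the amount of single product, in percent of the substrate charged, at that time

- the earlier runs were read with a standard deviation of 1.5 percentage points

- Fastest rung: in Tuesday's run, single product reads 5% at 0.333 h and 5% at 1.33 h, while substrate reads 97% and then 85%. I treat single product as an intermediate in quasi-steady state, made and consumed at about equal rates.
- Middle rung: I take substrate loss as first order in the reagent charged. Saturday's 47% of substrate at 1.33 h, scaled to the new flask's reagent, gives a substrate half-life near 2.44 h.
- Slowest rung: in Saturday's run, single product drifts from 17% at 5.00 h to 10% at 20.0 h, a decline I keep apart from the height of the peak.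
- The quantity I take as nearly constant, with substrate charged at 0.50 M, is the ceiling ratio g, the peak concentration of single product over the reagent charged. The highest readings give 0.0893 on Tuesday and 0.0773 on Saturday, so I carry their mean, 0.0833.
- For the new flask, g times its reagent over its substrate gives 9.16%, and I expect the peak before 2.44 h.
- The forecast gives 9.5% at 2.3 h, and its reasoning reaches “about 9%, consistent with interpolating between the peaks”.
- The new flask peaks at 10.1% after 1.42 h, earlier than my half-life, with 66.6% of the substrate left. Its own g is 0.0915, and at 1.69 h single product is made at 0.926 of the rate at which it is used up, each step taken net.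

    substrate + reagent → single product (k = 1.22 × 10⁻⁴ L mol⁻¹ s⁻¹)
    reagent + single product → double product (k = 1.35 × 10⁻⁵ L mol⁻¹ s⁻¹)
    substrate + single product → side product (k = 7.56 × 10⁻⁴ L mol⁻¹ s⁻¹)
    reagent ⇌ dormant form (K = 2.18, k = 6.22 × 10⁻⁵ s⁻¹)

- The neighbouring flask holds 0.14 M of reagent, with the substrate unchanged. The same g predicts a peak of 2.33% there, and that flask gives 2.63%.

All runs were computed for substances that don't exist; scatter was added.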